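## Analysis of the target

The target consists of three rings joined by two methylene bridges: a central benzene ring A that carries a substituent on every carbon, and two identical 6-ethyl-4-hydroxy-5-methyl-2H-pyran-2-one rings (B and B') attached through C3' to the CH2 groups on C3 and C5 of ring A. Ring A is a phloroglucinol: C2, C4 and C6 carry hydroxyl groups and C1 carries the (2R)-2-methylbutanoyl group, so oxygen and carbon substituents alternate around the ring. The only stereocentre is Cα of the acyl chain (R); it has no stereochemical partner, but it lies next to an aryl ketone and can be lost by enolisation, so it is best bought and then kept away from strong acid and base. Apart from this side chain the molecule has a mirror plane through C1 and C4, which invites a twofold attachment of one pyranone building block. Sensitive points are the electron-rich triphenol (oxidation), the two enol lactones (ring opening by hard nucleophiles) and above all the two CH2 bridges, each flanked by a phenol and an enol, which can fragment to quinone methides or cyclodehydrate to fused pyranochromenes under forcing acid or base. The difficulty is the hexasubstituted ring A: C1 must be told apart from C3 and C5, and the three oxygens from one another, which stepwise electrophilic substitution of a symmetrical trihydroxybenzene does not do cleanly. The strategy rests on the 1,3,5-oxygen/1,3,5-carbon alternation of ring A: O4 can come from a cyclobutenone carbonyl, O6 from the 3-alkoxy group of that cyclobutenone and O2 from the oxygen of an ynol ether, while C5 and C3 arrive with their one-carbon arms and C1 is left as the single C–H of the new arene.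

## Retrosynthetic reasoning

**Target 33 to ethyl ether 32.** The last bond cut is the O–ethyl bond at C6. This oxygen sits ortho to the aryl ketone, so a chelating Lewis acid can remove the ethyl group selectively. The cleavage is placed last because the same reagent would also cleave benzylic methyl ethers, and these are gone only after the pyranones are attached.

**32 to diol 22 and two molecules of pyranone 28.** Both CH2–C3' bonds are cut. C3' of 28 is the innate nucleophile of a 4-hydroxy-2-pyranone, and the methoxymethyl groups on C3 and C5 of 22 are latent ortho-quinone methides through the neighbouring phenols. Ring A of 22 has no free carbon, so it cannot condense with itself. Cutting the ring A–CH2 bonds instead would need a ring A with three open positions and no way to tell C1 from C3 and C5. The gain is convergence: one purified pyranone is used twice.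

**28 to diketo ester 27, then to keto ester 23 and amide 24.** The lactone O1'–C2' bond and the C5'–C6' bond are cut. The forward steps are a γ-acylation of a β-keto ester dianion and a lactonisation, both with fixed regiochemistry.

**22 to bis-silyl ketone 21, then to aryl bromide 15 and amide 18.** The C1–acyl bond is cut as aryl anion plus acyl cation. An electrophilic acylation of the arene is avoided on purpose: its Lewis acid would ionise the two methoxymethyl groups while a nucleophilic ring position is still open, and an α-branched acylating agent under such conditions risks its configuration. A halogen–lithium exchange at C1 and addition to the N-methoxy-N-methylamide 18 are regiospecific and non-enolising. Amide 18 comes from acid 16, which supplies the stereocentre.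

**15 to bromophenol 14 to phenol 13.** The O–silyl bond and the C1–Br bond are cut. Phenol 13 has a single ring C–H, para to its free hydroxyl, so bromination needs no regiocontrol; the hydroxyl is then masked with a silyl group that leaves together with the triisopropylsilyl group.

**13 to cyclobutenone 4 and ynol ether 8 (key disconnection).** Ring A is cut at C1–C2 and C3–C4; the C4–C5 bond is broken and re-formed in the cascade. This is the only cut that delivers all six substituents with the right neighbours in one operation: the carbonyl of 4 becomes O4, its ethoxy group O6, its C4 with the methoxymethyl arm becomes C5, and its C2–H becomes C1. The alkyne 8 supplies C3 with its arm and C2 with the silyloxy group. The forward reaction has to achieve one regiochemical event, the union of the ketene carbonyl carbon with the alkyne carbon remote from oxygen.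

**4 to acid chloride 1 and ethoxyacetylene 2; 8 to methyl propargyl ether 5.** The four-membered ring is cut into ketene 3 and alkyne 2, a cycloaddition with fixed regiochemistry. The O–Si and C–O bonds of 8 lead back through ynolate 7 and acetylide 6 to 5. All of 1, 2, 5, 16, 23 and 24 are purchased.

## Alternatives that were turned down

**Alternative 1:** Both pyranone rings are cut at C4'–C5' and O1'–C2'. This leads to a ring A that already carries the acyl group, three benzyl ethers and two malonyl dichloride arms, 2,2'-{[2,4,6-tris(benzyloxy)-5-((2R)-2-methylbutanoyl)-1,3-phenylene]bis(methylene)}dimalonyl tetrachloride A2, and to two molecules of pentan-3-one A3. In the forward step A2 is heated with A3; on each arm the enol carbon of the ketone is acylated by one acid chloride and the enol oxygen by the other, giving the tri-O-benzyl ether A1 of the target.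

- For: the ketone A3 is symmetrical, so there is no regiochemical question, and both heterocycles form in one operation. The benzyl ethers leave by neutral hydrogenolysis; on this last deprotection the plan is stronger than the Lewis-acid dealkylation of 32.
- Against: A2 is a fourfold acid chloride that must be built in many steps on a ring A whose C1/C3/C5 differentiation is still unsolved. Monosubstituted malonyl chlorides lose hydrogen halide to chlorocarbonyl ketenes that oligomerise. Four acylations of an unactivated ketone must all succeed. The hot, acidic medium meets benzyl ethers on a trioxygenated ring and an enolisable chiral ketone, which is itself a competing enol donor.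
- Comparison: the chosen route forms the pyranone once, by two well-behaved steps (23 to 28), joins it under weak acid catalysis, and fixes the ring A pattern by pericyclic regiocontrol.

**Alternative 2:** Ring A is cut at C2–C3 and C5–C6, giving the symmetrical ketone 3,3'-(3-oxopentane-1,5-diyl)bis(6-ethyl-4-methoxy-5-methyl-2H-pyran-2-one) A5 and malonyl dichloride A6. The forward step is a twofold C-acylation of the two α-carbons of A5 by A6, followed by alkoxide equilibration to the aromatic triol 2,4-bis[(6-ethyl-4-methoxy-5-methyl-2-oxo-2H-pyran-3-yl)methyl]benzene-1,3,5-triol A4.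

- For: the symmetry is used fully, both arms are in place before ring A exists, and ring A needs no protecting groups. On protecting-group economy this plan is stronger than the chosen one.
- Against: a ketone and A6 close preferentially through oxygen to a 4-hydroxy-2-pyranone, so C,C-diacylation is the disfavoured path. The alkoxide needed to funnel material to the arene also opens or trans-etherifies the 4-methoxy-2-pyranones of the arms. A4 still lacks the acyl group, which would have to be introduced by a Lewis-acid acylation with an α-chiral acyl donor on a skeleton with acid-labile bridges. The two pyranone methyl ethers must then be removed.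
- Comparison: the chosen route introduces the acyl group by an aryllithium on a protected ring before any bridge exists, and its pyranone is never protected.

**Alternative 3:** Both pyranones are cut at C5'–C6' and O1'–C2', giving dimethyl 2,2'-[(2,4,6-trimethoxy-1,3-phenylene)bis(methylene)]bis(3-oxopentanoate) A8 and two molecules of amide 24. In the forward step the bis(dianion) of A8 is acylated at both γ-carbons by 24 and the 3,5-dioxo esters lactonise on acidification to 3,3'-[(2,4,6-trimethoxy-1,3-phenylene)bis(methylene)]bis(6-ethyl-4-hydroxy-5-methyl-2H-pyran-2-one) A7.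

- For: the ring-forming chemistry is the same dependable dianion acylation used here for 28 (steps 9 and 10). Ring A comes from a cheap symmetrical arene, and no small ring or ynol ether is needed. On robustness and scalability of the carbon–carbon bond formation this plan is equal or stronger.
- Against: a tetra-anion of an α-substituted keto ester is hard to form completely and to acylate twice. A7 still needs the acyl group at C1, again by Lewis-acid acylation in the presence of free pyranone hydroxyls and the bridges. Of its three aryl methyl ethers only the two flanking the new ketone can be removed with chelation assistance; the C4 ether needs forcing dealkylation that the bridges, lactones and stereocentre are unlikely to survive.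
- Comparison: the chosen route gives three differentiated oxygens from the moment ring A is formed (free hydroxyl, silyl ether, ethyl ether), so only the one alkyl ether ortho to the ketone has to be cleaved at the end.

Key step: step 3

Remark: acid 16 is taken as purchased in enantiopure form; in step 11 the two arms are drawn as reacting one after the other, the arm next to the ethoxy group first, which does not affect the product.

## Route

Step 1
Reactants: 1 3-methoxypropanoyl chloride; 2 ethoxyacetylene
Product: 4 rac-3-ethoxy-4-(methoxymethyl)cyclobut-2-en-1-one, via (methoxymethyl)ketene 3 (not isolated)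
Conditions: Et3N (1.3 equiv), 2 (1.5 equiv, solution in hexanes), Et2O, 0 °C → rt, slow addition of 1
Reagents that add atoms: none
Why: Dehydrochlorination of 1 gives aldoketene 3, which is trapped as it forms by the electron-rich alkyne in a regioselective (2+2) cycloaddition (alkyne CH to the ketene carbonyl carbon, C–OEt to the ketene α-carbon), the standard entry to 4-substituted 3-ethoxycyclobutenones; methoxide is too poor a leaving group for β-elimination to compete with chloride loss, slow addition keeps 3 from dimerising, and the racemic C4 is destroyed in step 3.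

Step 2
Reactants: 5 methyl propargyl ether
Product: 8 triisopropyl[(3-methoxyprop-1-yn-1-yl)oxy]silane, via lithium acetylide 6 (not isolated), via lithium ynolate 7 (not isolated)
Conditions: LiN(SiMe3)2 (2.1 equiv), THF, −78 °C; t-BuOOH (1.0 equiv, in decane), −78 → 0 °C; TIPSOTf (1.2 equiv), −78 °C; pentane/aq. NaHCO3 work-up
Reagents that add atoms: tert-butyl hydroperoxide, CC(C)(C)OO; triisopropylsilyl trifluoromethanesulfonate, CC(C)[Si](OS(=O)(=O)C(F)(F)F)(C(C)C)C(C)C
Why: Oxidation of a lithium acetylide by lithium tert-butyl peroxide (made in the flask) transfers one oxygen atom to carbon and gives the ynolate, which the bulky silyl triflate captures on oxygen; loss of methoxide from 7 would have to form propadienone and is therefore unfavourable, and the basic work-up protects the acid-sensitive ynol ether.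

Step 3
Reactants: 4 rac-3-ethoxy-4-(methoxymethyl)cyclobut-2-en-1-one; 8 triisopropyl[(3-methoxyprop-1-yn-1-yl)oxy]silane
Product: 13 3-ethoxy-2,6-bis(methoxymethyl)-5-[(triisopropylsilyl)oxy]phenol, via vinylketene 9 (not isolated), via 4-alkenylcyclobutenone 10 (not isolated), via dienylketene 11 (not isolated), via cyclohexadienone 12 (not isolated)
Conditions: toluene (0.2 M), 80 °C then 110 °C, sealed tube, 8 (1.3 equiv)
Reagents that add atoms: none
Why: This is a Danheiser benzannulation: on heating, 4 opens by a conrotatory 4π electrocyclic reaction, the methoxymethyl group turning outward, to the (2-ethoxyvinyl)ketene 9, whose carbonyl carbon is attacked by the alkyne carbon remote from oxygen in a (2+2) cycloaddition that gives 10. Cyclobutenone 10 opens in a second 4π step to dienylketene 11, which closes ring A by a thermal disrotatory 6π electrocyclisation (bond C4–C5) to dienone 12, and 12 enolises to phenol 13. The closest known reaction type is the benzannulation of 3-alkyl- and 3-arylcyclobutenones with triisopropylsilyl ynol ethers to resorcinol monosilyl ethers; the 3-ethoxy group is the less common element, but the 3-oxy-4-alkenylcyclobutenones through which every heteroalkyne benzannulation passes open under the same conditions, so the vinylogous-ester stabilisation of 4 should only raise the temperature needed. Regiochemistry is the one selectivity the step must deliver and it is fixed by polarity: the silyloxy oxygen makes the CH2OMe-bearing alkyne carbon the nucleophile and the ketene carbonyl carbon is the electrophile, so the new C3–C4 and C1–C2 bonds place carbonyl oxygen, silyloxy oxygen and ethoxy oxygen 1,3,5 to one another. The opening of 10 is reversible and only the isomer of 11 with the alkenyl group turned toward the ketene can cyclise, so the unproductive rotamer returns to 10. No stereocentre survives, since the sp3 carbons of 4, 10 and 12 all become aromatic. The 2,6-disubstituted phenol 13 is a poor trap for ketene 9, which should limit aryl ester by-products.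

Step 4
Reactants: 13 3-ethoxy-2,6-bis(methoxymethyl)-5-[(triisopropylsilyl)oxy]phenol
Product: 14 4-bromo-3-ethoxy-2,6-bis(methoxymethyl)-5-[(triisopropylsilyl)oxy]phenol
Conditions: NBS (1.0 equiv), CH2Cl2, −78 → −20 °C, dark
Reagents that add atoms: N-bromosuccinimide, O=C1CCC(=O)N1Br
Why: Electrophilic aromatic bromination at the only unsubstituted ring carbon, para to the free hydroxyl and ortho to two further oxygens; one equivalent at low temperature in the dark avoids ipso attack at the arm-bearing carbons and radical benzylic bromination.

Step 5
Reactants: 14 4-bromo-3-ethoxy-2,6-bis(methoxymethyl)-5-[(triisopropylsilyl)oxy]phenol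
Product: 15 {4-bromo-3-ethoxy-2,6-bis(methoxymethyl)-5-[(triisopropylsilyl)oxy]phenoxy}(tert-butyl)dimethylsilane
Conditions: TBSCl (1.5 equiv), imidazole (3 equiv), DMF, rt
Reagents that add atoms: tert-butyldimethylsilyl chloride, CC(C)(C)[Si](C)(C)Cl
Why: Standard imidazole-promoted silylation of a phenol; the acidic proton must be masked before halogen–lithium exchange, the two ortho CH2 groups are small enough for this silyl chloride, and the group leaves together with the triisopropylsilyl group in step 8.

Step 6
Reactants: 16 (R)-2-methylbutanoic acid
Product: 18 (2R)-N-methoxy-N,2-dimethylbutanamide, via acyl imidazole 17 (not isolated)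
Conditions: CDI (1.1 equiv), CH2Cl2, 0 °C → rt; MeNH(OMe)·HCl (1.2 equiv), rt
Reagents that add atoms: N,O-dimethylhydroxylamine hydrochloride, CNOC.Cl
Why: Weinreb amide formation through the acyl imidazole; activation without an acid chloride and without a tertiary amine avoids ketene formation, so Cα keeps its R configuration.

Step 7
Reactants: 15 {4-bromo-3-ethoxy-2,6-bis(methoxymethyl)-5-[(triisopropylsilyl)oxy]phenoxy}(tert-butyl)dimethylsilane; 18 (2R)-N-methoxy-N,2-dimethylbutanamide
Product: 21 (2R)-1-{4-[(tert-butyldimethylsilyl)oxy]-2-ethoxy-3,5-bis(methoxymethyl)-6-[(triisopropylsilyl)oxy]phenyl}-2-methylbutan-1-one, via aryllithium 19 (not isolated), via lithium hemiaminal adduct 20 (not isolated)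
Conditions: t-BuLi (2.05 equiv), Et2O, −78 °C; 18 (1.3 equiv), −78 → −30 °C; aq. NH4Cl
Reagents that add atoms: none
Why: Bromine–lithium exchange with two equivalents of t-BuLi is faster than any deprotonation, and aryllithium 19 adds to the Weinreb amide to give the chelated adduct 20, which does not collapse before the quench, so neither over-addition nor enolisation of the ketone can occur and the stereocentre from 16 is carried through unchanged; Et2O and −78 °C are chosen to suppress 1,3-migration of the ortho triisopropylsilyl group from oxygen to carbon.

Step 8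
Reactants: 21 (2R)-1-{4-[(tert-butyldimethylsilyl)oxy]-2-ethoxy-3,5-bis(methoxymethyl)-6-[(triisopropylsilyl)oxy]phenyl}-2-methylbutan-1-one
Product: 22 (2R)-1-[2-ethoxy-4,6-dihydroxy-3,5-bis(methoxymethyl)phenyl]-2-methylbutan-1-one
Conditions: Bu4NF (2.2 equiv), AcOH (2.5 equiv), THF, 0 °C
Reagents that add atoms: none
Why: Fluoride cleaves both aryl silyl ethers; acetic acid buffers the phenoxides so that neither expulsion of methoxide from the ortho methoxymethyl groups nor enolisation next to the ketone is triggered.

Step 9
Reactants: 23 methyl 3-oxopentanoate; 24 N-methoxy-N-methylpropanamide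
Product: 27 methyl 4-methyl-3,5-dioxoheptanoate (racemic, keto–enol mixture), via dilithium dianion 25 (not isolated), via dilithium hemiaminal adduct 26 (not isolated)
Conditions: LiN(iPr)2 (2.1 equiv), THF, 0 °C; 24 (0.9 equiv), −78 → 0 °C; 1 M HCl
Reagents that add atoms: none
Why: Huckin–Weiler dianion chemistry: the dianion of the β-keto ester is acylated at its more nucleophilic γ-carbon and the Weinreb amide stops at the ketone level because adduct 26 persists until acidification; the new CH(CH3) centre is racemic and becomes sp2 in step 10.

Step 10
Reactants: 27 methyl 4-methyl-3,5-dioxoheptanoate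
Product: 28 6-ethyl-4-hydroxy-5-methyl-2H-pyran-2-one
Conditions: DBU (1.5 equiv), toluene, 110 °C; then 1 M HCl
Reagents that add atoms: none
Why: Base-mediated lactonisation of a 3,5-dioxo ester: the enolate oxygen at C5 attacks the ester, methoxide is lost and the ring tautomerises to the aromatic 4-hydroxy-2-pyranone.

Step 11
Reactants: 22 (2R)-1-[2-ethoxy-4,6-dihydroxy-3,5-bis(methoxymethyl)phenyl]-2-methylbutan-1-one; 28 6-ethyl-4-hydroxy-5-methyl-2H-pyran-2-one
Product: 32 3,3'-{[4-ethoxy-2,6-dihydroxy-5-((2R)-2-methylbutanoyl)-1,3-phenylene]bis(methylene)}bis(6-ethyl-4-hydroxy-5-methyl-2H-pyran-2-one), via ortho-quinone methide 29 (not isolated), via mono-adduct 30 (not isolated), via ortho-quinone methide 31 (not isolated)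
Conditions: 28 (2.5 equiv), PPTS (20 mol %), MeCN, 60 °C
Reagents that add atoms: none
Why: Acid-catalysed loss of methanol from an ortho-hydroxybenzyl methyl ether gives an ortho-quinone methide (each benzylic carbon has oxygen at both ortho positions and at the para position, the acyl group being meta), and conjugate addition of C3' of the 4-hydroxy-2-pyranone restores the arene, the known coupling of quinone methide precursors with 4-hydroxycoumarins and pyranones; ring A has no free carbon and cannot oligomerise, C–C bond formation is the only irreversible event so O-alkylated material should return, and the weak acid and the excess of 28 are meant to suppress cyclodehydration and double alkylation of one pyranone.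

Step 12
Reactants: 32 3,3'-{[4-ethoxy-2,6-dihydroxy-5-((2R)-2-methylbutanoyl)-1,3-phenylene]bis(methylene)}bis(6-ethyl-4-hydroxy-5-methyl-2H-pyran-2-one)
Product: 33 3,3'-{[2,4,6-trihydroxy-5-((2R)-2-methylbutanoyl)-1,3-phenylene]bis(methylene)}bis(6-ethyl-4-hydroxy-5-methyl-2H-pyran-2-one)
Conditions: BCl3 (8 equiv), CH2Cl2, −78 → 0 °C; then H2O
Reagents that add atoms: none
Why: BCl3 binds the ketone and the ortho ethoxy oxygen in a six-membered chelate and chloride removes the ethyl group by SN2, the standard chelation-controlled cleavage of an alkyl aryl ether ortho to a carbonyl; no other alkyl ether is left, and the excess covers the five hydroxyl groups, whose borates are hydrolysed on work-up.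

## Compound list

1 | 3-methoxypropanoyl chloride | COCCC(=O)Cl | starting material
2 | ethoxyacetylene (ethoxyethyne) | CCOC#C | starting material
3 | (methoxymethyl)ketene (4-methoxybut-1-en-1-one) | COCC=C=O | intermediate
4 | rac-3-ethoxy-4-(methoxymethyl)cyclobut-2-en-1-one | CCOC1=CC(=O)C1COC | intermediate
5 | methyl propargyl ether (3-methoxyprop-1-yne) | COCC#C | starting material
6 | lithium 3-methoxyprop-1-yn-1-ide | [Li]C#CCOC | intermediate
7 | lithium 3-methoxyprop-1-yn-1-olate | [Li]OC#CCOC | intermediate
8 | triisopropyl[(3-methoxyprop-1-yn-1-yl)oxy]silane | COCC#CO[Si](C(C)C)(C(C)C)C(C)C | intermediate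
9 | (3Z)-3-ethoxy-5-methoxypenta-1,3-dien-1-one | COC/C=C(OCC)/C=C=O | intermediate
10 | rac-4-[(1Z)-1-ethoxy-3-methoxyprop-1-en-1-yl]-2-(methoxymethyl)-3-[(triisopropylsilyl)oxy]cyclobut-2-en-1-one | O=C1C(COC)=C(O[Si](C(C)C)(C(C)C)C(C)C)C1/C(OCC)=C/COC | intermediate
11 | (3E,5Z)-5-ethoxy-7-methoxy-2-(methoxymethyl)-3-[(triisopropylsilyl)oxy]hepta-1,3,5-trien-1-one | O=C=C(COC)/C(O[Si](C(C)C)(C(C)C)C(C)C)=C\C(OCC)=C\COC | intermediate
12 | rac-5-ethoxy-2,6-bis(methoxymethyl)-3-[(triisopropylsilyl)oxy]cyclohexa-2,4-dien-1-one | O=C1C(COC)=C(O[Si](C(C)C)(C(C)C)C(C)C)C=C(OCC)C1COC | intermediate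
13 | 3-ethoxy-2,6-bis(methoxymethyl)-5-[(triisopropylsilyl)oxy]phenol | COCc1c(O)c(COC)c(OCC)cc1O[Si](C(C)C)(C(C)C)C(C)C | intermediate
14 | 4-bromo-3-ethoxy-2,6-bis(methoxymethyl)-5-[(triisopropylsilyl)oxy]phenol | COCc1c(O)c(COC)c(OCC)c(Br)c1O[Si](C(C)C)(C(C)C)C(C)C | intermediate
15 | {4-bromo-3-ethoxy-2,6-bis(methoxymethyl)-5-[(triisopropylsilyl)oxy]phenoxy}(tert-butyl)dimethylsilane | COCc1c(O[Si](C)(C)C(C)(C)C)c(COC)c(OCC)c(Br)c1O[Si](C(C)C)(C(C)C)C(C)C | intermediate
16 | (R)-2-methylbutanoic acid | OC(=O)[C@H](C)CC | starting material
17 | (2R)-1-(1H-imidazol-1-yl)-2-methylbutan-1-one | O=C([C@H](C)CC)n1ccnc1 | intermediate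
18 | (2R)-N-methoxy-N,2-dimethylbutanamide | CON(C)C(=O)[C@H](C)CC | intermediate
19 | {4-[(tert-butyldimethylsilyl)oxy]-2-ethoxy-3,5-bis(methoxymethyl)-6-[(triisopropylsilyl)oxy]phenyl}lithium | [Li]c1c(OCC)c(COC)c(O[Si](C)(C)C(C)(C)C)c(COC)c1O[Si](C(C)C)(C(C)C)C(C)C | intermediate
20 | lithium (2R)-1-{4-[(tert-butyldimethylsilyl)oxy]-2-ethoxy-3,5-bis(methoxymethyl)-6-[(triisopropylsilyl)oxy]phenyl}-1-[methoxy(methyl)amino]-2-methylbutan-1-olate (C1 unspecified) | CCOc1c(COC)c(O[Si](C)(C)C(C)(C)C)c(COC)c(O[Si](C(C)C)(C(C)C)C(C)C)c1C(O[Li])(N(C)OC)[C@H](C)CC | intermediate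
21 | (2R)-1-{4-[(tert-butyldimethylsilyl)oxy]-2-ethoxy-3,5-bis(methoxymethyl)-6-[(triisopropylsilyl)oxy]phenyl}-2-methylbutan-1-one | CCOc1c(COC)c(O[Si](C)(C)C(C)(C)C)c(COC)c(O[Si](C(C)C)(C(C)C)C(C)C)c1C(=O)[C@H](C)CC | intermediate
22 | (2R)-1-[2-ethoxy-4,6-dihydroxy-3,5-bis(methoxymethyl)phenyl]-2-methylbutan-1-one | CCOc1c(COC)c(O)c(COC)c(O)c1C(=O)[C@H](C)CC | intermediate
23 | methyl 3-oxopentanoate | CCC(=O)CC(=O)OC | starting material
24 | N-methoxy-N-methylpropanamide | CCC(=O)N(C)OC | starting material
25 | dilithium dianion of methyl 3-oxopentanoate (C2,C4-dianion) | [Li+].[Li+].C[CH-]C(=O)[CH-]C(=O)OC | intermediate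
26 | dilithium salt of methyl 5-hydroxy-5-[methoxy(methyl)amino]-4-methyl-3-oxoheptanoate (enolate alkoxide) | [Li+].[Li+].CCC([O-])(N(C)OC)C(C)C([O-])=CC(=O)OC | intermediate
27 | methyl 4-methyl-3,5-dioxoheptanoate (racemic) | CCC(=O)C(C)C(=O)CC(=O)OC | intermediate
28 | 6-ethyl-4-hydroxy-5-methyl-2H-pyran-2-one | CCc1oc(=O)cc(O)c1C | intermediate
29 | 5-ethoxy-3-hydroxy-2-(methoxymethyl)-4-[(2R)-2-methylbutanoyl]-6-methylidenecyclohexa-2,4-dien-1-one | O=C1C(=C)C(OCC)=C(C(=O)[C@H](C)CC)C(O)=C1COC | intermediate
30 | 3-{[2-ethoxy-4,6-dihydroxy-5-(methoxymethyl)-3-((2R)-2-methylbutanoyl)phenyl]methyl}-6-ethyl-4-hydroxy-5-methyl-2H-pyran-2-one | CCc1oc(=O)c(Cc2c(O)c(COC)c(O)c(C(=O)[C@H](C)CC)c2OCC)c(O)c1C | intermediate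
31 | 3-{[2-ethoxy-4-hydroxy-3-((2R)-2-methylbutanoyl)-5-methylidene-6-oxocyclohexa-1,3-dien-1-yl]methyl}-6-ethyl-4-hydroxy-5-methyl-2H-pyran-2-one | O=C1C(=C)C(O)=C(C(=O)[C@H](C)CC)C(OCC)=C1Cc2c(O)c(C)c(CC)oc2=O | intermediate
32 | 3,3'-{[4-ethoxy-2,6-dihydroxy-5-((2R)-2-methylbutanoyl)-1,3-phenylene]bis(methylene)}bis(6-ethyl-4-hydroxy-5-methyl-2H-pyran-2-one) | CCc1oc(=O)c(Cc2c(O)c(Cc3c(O)c(C)c(CC)oc3=O)c(O)c(C(=O)[C@H](C)CC)c2OCC)c(O)c1C | intermediate
33 | 3,3'-{[2,4,6-trihydroxy-5-((2R)-2-methylbutanoyl)-1,3-phenylene]bis(methylene)}bis(6-ethyl-4-hydroxy-5-methyl-2H-pyran-2-one) | CCc1oc(=O)c(Cc2c(O)c(Cc3c(O)c(C)c(CC)oc3=O)c(O)c(C(=O)[C@H](C)CC)c2O)c(O)c1C | target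

## Step count and least certain steps

Total: 12 steps. Longest linear sequence: 8 steps (steps 1, 3, 4, 5, 7, 8, 11, 12).

**Step 3 (key step).** The most likely failure is a mismatch of rates. Ring opening of 4 is slowed by its vinylogous-ester stabilisation, so the temperature needed may be one at which ynol ether 8 is consumed by adventitious hydrolysis or oligomerisation, phenol 13 slowly loses methanol from its ortho methoxymethyl groups, or the ketene is intercepted by the product phenol before the alkyne.
Fallback: it sets out from ynol ether 8 and comes back at phenol 13, with an open-chain precursor of ketene 9 in place of 4. Purchased methyl 5-methoxy-3-oxopentanoate F1 is O-ethylated with triethyl orthoformate and catalytic TsOH at room temperature to methyl (2E)-3-ethoxy-5-methoxypent-2-enoate F2. LiOH saponification gives (2E)-3-ethoxy-5-methoxypent-2-enoic acid F3, and oxalyl chloride gives (2E)-3-ethoxy-5-methoxypent-2-enoyl chloride F4. Slow addition of F4 to Et3N and 8 in toluene at room temperature should generate 9 by 1,4-dehydrochlorination (γ-deprotonation) without any electrocyclic opening. Alkyne 8 captures 9 as cyclobutenone 10, and warming to 80 °C then carries 10 through 11 and 12 to 13.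

**Step 2.** The most likely failure is incomplete oxygen transfer from the peroxide to the acetylide, with further loss of the ynol ether by hydrolysis or propargylic ionisation during isolation.
Fallback: it reaches the same ynolate by carbon-skeleton rearrangement (Kowalski ester homologation), starts from purchased methyl methoxyacetate F5 in place of alkyne 5 and comes back at ynolate 7. F5 is treated at −78 °C with LiCHBr2 (from CH2Br2 and lithium 2,2,6,6-tetramethylpiperidide) to give the enolate lithium 1,1-dibromo-3-methoxyprop-1-en-2-olate F6. n-BuLi then induces bromine–lithium exchange and 1,2-shift of the methoxymethyl group to 7, which is silylated on oxygen with TIPSCl to give 8.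

**Step 7.** The most likely failure is that the hindered aryllithium adds too slowly to the α-branched amide. On warming, migration of the triisopropylsilyl group from oxygen to the lithiated carbon, or deprotonation of the amide, would then take over.
Fallback: it sets out from bromide 15 and amide 18 and comes back at ketone 21, using a smaller and more electrophilic acyl equivalent. Amide 18 is reduced with LiAlH4 at −78 °C to (2R)-2-methylbutanal F7, kept as a cold ether solution. Aryllithium 19, generated as in step 7, should add to F7 at −78 °C to give (2R)-1-{4-[(tert-butyldimethylsilyl)oxy]-2-ethoxy-3,5-bis(methoxymethyl)-6-[(triisopropylsilyl)oxy]phenyl}-2-methylbutan-1-ol F8 as a mixture of carbinol epimers. Dess–Martin periodinane in buffered CH2Cl2 oxidises F8 to 21 without touching Cα.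

**Step 11.** The most likely failure is ionisation of the benzylic ethers without clean carbon–carbon bond formation: stalling after the first arm, double alkylation of one pyranone carbon, or acid-promoted cyclodehydration across a new bridge.
Fallback: it sets out from ketone 21 and comes back at 32, replacing the quinone methide by a reductive alkylation. DDQ in wet CH2Cl2 oxidises both methoxymethyl groups to give 2-[(tert-butyldimethylsilyl)oxy]-4-ethoxy-5-[(2R)-2-methylbutanoyl]-6-[(triisopropylsilyl)oxy]benzene-1,3-dicarbaldehyde F9. Knoevenagel condensation of F9 with pyranone 28 under L-proline catalysis in the presence of Hantzsch ester, which reduces each alkylidene as it forms, gives the bis-silyl ether 3,3'-{[2-[(tert-butyldimethylsilyl)oxy]-4-ethoxy-5-((2R)-2-methylbutanoyl)-6-[(triisopropylsilyl)oxy]-1,3-phenylene]bis(methylene)}bis(6-ethyl-4-hydroxy-5-methyl-2H-pyran-2-one) F10. Bu4NF/AcOH then gives 32.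

**Step 12.** The most likely failure is Lewis-acid damage to the finished skeleton before dealkylation is complete: fragmentation or scrambling at the methylene bridges, cyclodehydration, or enolisation next to the boron-bound ketone.
Fallback: it sets out from ketone 21 and comes back at target 33, so that the dealkylation precedes the coupling. BCl3 at −78 °C should remove the ortho ethyl group of 21 and at the same time turn both benzylic methyl ethers into chlorides, giving (2R)-1-{4-[(tert-butyldimethylsilyl)oxy]-3,5-bis(chloromethyl)-2-hydroxy-6-[(triisopropylsilyl)oxy]phenyl}-2-methylbutan-1-one F11, which is used crude. CsF in MeCN in the presence of excess 28 then unmasks the phenoxides. These expel chloride to ortho-quinone methides, which are captured by the pyranone at C3' and deliver 33 without a Lewis acid on the bridged skeleton.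

## Further compounds

F1 | step 3 | methyl 5-methoxy-3-oxopentanoate | COCCC(=O)CC(=O)OC
F2 | step 3 | methyl (2E)-3-ethoxy-5-methoxypent-2-enoate | CCO/C(CCOC)=C/C(=O)OC
F3 | step 3 | (2E)-3-ethoxy-5-methoxypent-2-enoic acid | CCO/C(CCOC)=C/C(=O)O
F4 | step 3 | (2E)-3-ethoxy-5-methoxypent-2-enoyl chloride | CCO/C(CCOC)=C/C(=O)Cl
F5 | step 2 | methyl methoxyacetate | COCC(=O)OC
F6 | step 2 | lithium 1,1-dibromo-3-methoxyprop-1-en-2-olate | [Li]OC(COC)=C(Br)Br
F7 | step 7 | (2R)-2-methylbutanal | O=C[C@H](C)CC
F8 | step 7 | (2R)-1-{4-[(tert-butyldimethylsilyl)oxy]-2-ethoxy-3,5-bis(methoxymethyl)-6-[(triisopropylsilyl)oxy]phenyl}-2-methylbutan-1-ol (C1 epimers) | CCOc1c(COC)c(O[Si](C)(C)C(C)(C)C)c(COC)c(O[Si](C(C)C)(C(C)C)C(C)C)c1C(O)[C@H](C)CC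
F9 | step 11 | 2-[(tert-butyldimethylsilyl)oxy]-4-ethoxy-5-[(2R)-2-methylbutanoyl]-6-[(triisopropylsilyl)oxy]benzene-1,3-dicarbaldehyde | CCOc1c(C=O)c(O[Si](C)(C)C(C)(C)C)c(C=O)c(O[Si](C(C)C)(C(C)C)C(C)C)c1C(=O)[C@H](C)CC
F10 | step 11 | 3,3'-{[2-[(tert-butyldimethylsilyl)oxy]-4-ethoxy-5-((2R)-2-methylbutanoyl)-6-[(triisopropylsilyl)oxy]-1,3-phenylene]bis(methylene)}bis(6-ethyl-4-hydroxy-5-methyl-2H-pyran-2-one) | CCOc1c(Cc2c(O)c(C)c(CC)oc2=O)c(O[Si](C)(C)C(C)(C)C)c(Cc2c(O)c(C)c(CC)oc2=O)c(O[Si](C(C)C)(C(C)C)C(C)C)c1C(=O)[C@H](C)CC
F11 | step 12 | (2R)-1-{4-[(tert-butyldimethylsilyl)oxy]-3,5-bis(chloromethyl)-2-hydroxy-6-[(triisopropylsilyl)oxy]phenyl}-2-methylbutan-1-one | Oc1c(CCl)c(O[Si](C)(C)C(C)(C)C)c(CCl)c(O[Si](C(C)C)(C(C)C)C(C)C)c1C(=O)[C@H](C)CC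
A1 | alternative 1 | 3,3'-{[2,4,6-tris(benzyloxy)-5-((2R)-2-methylbutanoyl)-1,3-phenylene]bis(methylene)}bis(6-ethyl-4-hydroxy-5-methyl-2H-pyran-2-one) | CCc1oc(=O)c(Cc2c(OCc3ccccc3)c(Cc3c(O)c(C)c(CC)oc3=O)c(OCc3ccccc3)c(C(=O)[C@H](C)CC)c2OCc2ccccc2)c(O)c1C
A2 | alternative 1 | 2,2'-{[2,4,6-tris(benzyloxy)-5-((2R)-2-methylbutanoyl)-1,3-phenylene]bis(methylene)}dimalonyl tetrachloride | ClC(=O)C(Cc1c(OCc2ccccc2)c(CC(C(Cl)=O)C(Cl)=O)c(OCc2ccccc2)c(C(=O)[C@H](C)CC)c1OCc1ccccc1)C(Cl)=O
A3 | alternative 1 | pentan-3-one | CCC(=O)CC
A4 | alternative 2 | 2,4-bis[(6-ethyl-4-methoxy-5-methyl-2-oxo-2H-pyran-3-yl)methyl]benzene-1,3,5-triol | CCc1oc(=O)c(Cc2c(O)cc(O)c(Cc3c(OC)c(C)c(CC)oc3=O)c2O)c(OC)c1C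
A5 | alternative 2 | 3,3'-(3-oxopentane-1,5-diyl)bis(6-ethyl-4-methoxy-5-methyl-2H-pyran-2-one) | CCc1oc(=O)c(CCC(=O)CCc2c(OC)c(C)c(CC)oc2=O)c(OC)c1C
A6 | alternative 2 | malonyl dichloride | ClC(=O)CC(=O)Cl
A7 | alternative 3 | 3,3'-[(2,4,6-trimethoxy-1,3-phenylene)bis(methylene)]bis(6-ethyl-4-hydroxy-5-methyl-2H-pyran-2-one) | CCc1oc(=O)c(Cc2c(OC)cc(OC)c(Cc3c(O)c(C)c(CC)oc3=O)c2OC)c(O)c1C
A8 | alternative 3 | dimethyl 2,2'-[(2,4,6-trimethoxy-1,3-phenylene)bis(methylene)]bis(3-oxopentanoate) | CCC(=O)C(Cc1c(OC)cc(OC)c(CC(C(=O)CC)C(=O)OC)c1OC)C(=O)OC
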